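(The runs are calculated with constants of no real substance, and the scatter is random.)

Spring, with 0.17 mol% of free catalyst against 0.074 mol% in noon, made twice the target by 5.00 min, while the starting material unaccounted for stood at 44.8% against 52.2%. You asked for a quick number and your hunch was a race between two paths, so I take it up with what we have:

| setting | noon | spring | blue | violet | ochre |
|---|---|---|---|---|---|
| starting material | 0.13 M | 0.13 M | 0.13 M | 0.13 M | 0.13 M |
| reagent | 1.3 equiv | 1.3 equiv | 1.30 equiv | 1.30 equiv | 1.30 equiv |
| protic impurity | 0.13 M | 0.13 M | 0.130 M | 0.130 M | 0.130 M |
| free catalyst | 0.074 mol% | 0.17 mol% | 0.11 mol% | 0.11 mol% | 0.11 mol% |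
| remark | run made earlier | run made earlier |  |  |  |
| time |  |  | 4.0 min | 10 min | 25 min |

| run | time / min | catalyst intermediate A / % | starting material / % | target / % | catalyst intermediate C / % |
|---|---|---|---|---|---|
| noon | 0.417 | 1.6 | 86.2 | 2.9 | 0 |
| noon | 1.33 | 0.2 | 70.1 | 5.3 | 0 |
| noon | 2.00 | 0 | 57.4 | 10.3 | 0 |
| noon | 3.00 | 0 | 45.1 | 13.3 | 0.4 |
| noon | 5.00 | 0.6 | 26.7 | 21.1 | 0.2 |
| spring | 1.00 | 1.3 | 69.7 | 11.0 | 0.7 |
| spring | 2.00 | 0.9 | 50.1 | 20.2 | 0 |
| spring | 3.00 | 1.0 | 33.6 | 27.1 | 1.7 |
| spring | 4.00 | 0.6 | 23.6 | 34.9 | 0 |
| spring | 5.00 | 0.5 | 13.6 | 41.6 | 0 |

(scatter of a reading: 1 percentage point)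



- which of these there is most of at the end, counted by the starting material in it, blue (catalyst intermediate C / catalyst intermediate A / target / starting material)
- which of these there is most of at the end, counted by the starting material in it, violet (catalyst intermediate C / catalyst intermediate A / target / starting material)
- which of these there is most of at the end, counted by the starting material in it, ochre (catalyst intermediate C / catalyst intermediate A / target / starting material)
- final amount of the leader among these, as a percentage of the starting material charged, in blue
- final amount of the leader among these, as a percentage of the starting material charged, in violet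
- final amount of the leader among these, as a percentage of the starting material charged, in ochre

I let target form at a steady rate in proportion to the catalyst, and I let a side loss take a constant fraction of the remaining starting material per minute, the side constant. Then

remaining = (charge + balance) × exp(−side constant × time) − balance

final target = balance × ln(charge/balance + charge/charge)

Here the balance amount is the target rate over the side constant, the level of starting material at which both paths take it equally fast. Noon's target rate reads 0.0422 min⁻¹, and I solve for the side constant by going round:

first round, missing amount over time and mean amount: 0.165 min⁻¹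

put back into the formula: 0.175 min⁻¹

once more: 0.179 min⁻¹

Spring did not enter this, and with its own target rate the formula gives 13.4% of starting material at 5.00 min, where the reading is 13.6%.

For the recipe, the mean rate per loading of noon and spring gives a target rate of 0.0583 min⁻¹, so the balance amount is 32.6%. Blue at 4.0 min then holds 32.2% of starting material and 23.3% of target. In this reckoning the starting material reaches zero at 7.85 min, earlier than violet's 10 min, so as an estimate I put violet and ochre both at 45.8% of target.

The forecast names starting material at 31% (27% to 35%) for blue, target at 40% (35% to 46%) for violet and target at 41% (34% to 49%) for ochre, on the ground that “Most of it therefore goes down an uncatalysed side path”. It has my leaders, and my estimate of the final target stands higher than its violet figure.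

Blue ends with starting material leading at 30.3%, violet with target at 44.5%, ochre with target at 45.3%.

    starting material + free catalyst ⇌ catalyst intermediate A (K = 461 M⁻¹, k = 21500 M⁻¹ min⁻¹)
    reagent + catalyst intermediate A ⇌ catalyst intermediate B (K = 2.00 M⁻¹, k = 514 M⁻¹ min⁻¹)
    starting material + protic impurity → quenched substrate (k = 2.02 M⁻¹ min⁻¹)
    catalyst intermediate C ⇌ free catalyst + target (K = 0.123 M, k = 251 min⁻¹)
    catalyst intermediate B → catalyst intermediate C (k = 12300 min⁻¹)

Ochre's target lies 0.50 percentage points under the estimate from the balance amount. In violet at 5.00 min, catalyst intermediate A, the resting state at that moment, holds 66.1% of the catalyst, and it meets the reagent in the next step. For the neighbour, violet's recipe with 0.330 equiv of reagent, I try scaling the target rate by the reagent charge. Its balance amount becomes 8.28%, which gives 14.8% of target and 9.80% of starting material at 10 min. That neighbour holds 15.5% of target and 17.1% of starting material.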